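**Plan**
- Retrosynthetic cuts: the C15–O ester; the C5–C6 ring bond (aldehyde plus iodoalkene); the lactone bonds O–C8 and C11–C7 together; C8–C9 (alkyne plus allylic bromide); C3–C4 (carbomagnesiation of propargyl alcohol).
- Enabling feature: O6 sits on the carbon next to C7. An ether tether O6–C13H2–C11(CO2H)2 (C13 is the later exocyclic CH2) lets a C11 radical reach C7 only in a 5-exo mode (temporary tetrahydrofuran ring A) and holds a CO2H 1,3 to C8 for the γ-lactone (ring B). The second CO2H is the activating group and leaves as CO2.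
- Forward order: C1–C5/C9/C10/C14/C15 chain; C8–C9 coupling to a C5′–C6–C7–C8 alkynol; tether; Mn(OAc)3 bicyclisation (rings A and B at once); ring A opened to 6-OH and C11=C13; C5′ cut off with NaIO4; ten-membered ring closed at C5–C6; O15 acylation.
- Stereochemistry: a temporary (S)-carbinol at C6, from (R)-glyceraldehyde acetonide, sets C7 (5-exo closure under allylic strain) and C8 (exo lactone closure). After its excision C6 is formed again (6R) in the Felkin–Anh-controlled ring closure.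
- Alkene geometry: C4=C5 from anti-carbomagnesiation/iodination, C1=C10 from SeO2 oxidation of the (E)-methyl group, side chain from acetate transposition.

Key step: step 13

Remark: atoms carry germacrane numbers throughout (C12 lactone carbonyl, C13 exocyclic methylene, C14 methyl on C10, C15 the CH2O carbon on C4; C5′ is the auxiliary carbon on C6 that is later removed); TBDPS = tert-butyldiphenylsilyl.

**Route**

Step 1
Reactants: 1 5-bromo-2-methylpent-2-ene; 2 prop-2-yn-1-ol
Product: 5 (2Z)-3-iodo-2-(4-methylpent-3-en-1-yl)prop-2-en-1-ol, via Grignard reagent 3 (not isolated), via alkenylmagnesium alkoxide 4 (not isolated)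
Conditions: Mg, THF, 40 °C; then 2 (0.4 equiv), CuI (10 mol%), Et2O/THF, reflux; then I2, −40 °C to rt
Reagents that add atoms: iodine (II)
Why: Copper-catalysed anti-carbomagnesiation of the magnesium alkoxide of 2 (alkyl to the internal carbon, magnesium to the terminal carbon in a five-membered chelate) and iodinolysis with retention should give the (Z)-iodoalkene with iodine cis to CH2OH, which fixes the later C4=C5 geometry (C3 trans to C6).

Step 2
Reactants: 5 (2Z)-3-iodo-2-(4-methylpent-3-en-1-yl)prop-2-en-1-ol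
Product: 6 TBDPS ether of 5
Conditions: TBDPSCl, imidazole, CH2Cl2, rt
Reagents that add atoms: tert-butyl(chloro)diphenylsilane (CC(C)(C)[Si](Cl)(c1ccccc1)c1ccccc1)
Why: Standard silylation of a primary allylic alcohol.

Step 3
Reactants: 6 TBDPS ether of 5
Product: 7 (2E,6Z)-7-iodo-2-methyl-6-(TBDPS-oxymethyl)hepta-2,6-dien-1-ol
Conditions: SeO2 (cat.), t-BuOOH, salicylic acid (cat.), CH2Cl2, 0 °C to rt
Reagents that add atoms: tert-butyl hydroperoxide (CC(C)(C)OO)
Why: SeO2-catalysed allylic oxidation (ene reaction, then 2,3-sigmatropic shift) should hydroxylate the (E)-methyl group of the electron-rich gem-dimethyl alkene and leave the iodoalkene alone, which sets the C1=C10 geometry (C2 trans to C9).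

Step 4
Reactants: 7 (2E,6Z)-7-iodo-2-methyl-6-(TBDPS-oxymethyl)hepta-2,6-dien-1-ol
Product: 8 (2E,6Z)-1-bromo-7-iodo-2-methyl-6-(TBDPS-oxymethyl)hepta-2,6-diene
Conditions: CBr4, PPh3, CH2Cl2, 0 °C
Reagents that add atoms: carbon tetrabromide (BrC(Br)(Br)Br)
Why: Appel bromination converts the primary allylic alcohol into the bromide under neutral conditions without allylic transposition.

Step 5
Reactants: 9 (4R)-2,2-dimethyl-1,3-dioxolane-4-carbaldehyde
Product: 10 (4S)-4-ethynyl-2,2-dimethyl-1,3-dioxolane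
Conditions: Bestmann–Ohira reagent, K2CO3, MeOH, 0 °C to rt
Reagents that add atoms: dimethyl (1-diazo-2-oxopropyl)phosphonate (CC(=O)C(=[N+]=[N-])P(=O)(OC)OC)
Why: Seyferth–Gilbert homologation in its Bestmann–Ohira form turns the aldehyde into the terminal alkyne without touching the stereocentre (the descriptor changes only because the priorities change).

Step 6
Reactants: 10 (4S)-4-ethynyl-2,2-dimethyl-1,3-dioxolane
Product: 11 (2S)-but-3-yne-1,2-diol
Conditions: AcOH/H2O (4:1), 40 °C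
Reagents that add atoms: none
Why: Acid-catalysed acetal hydrolysis frees the diol.

Step 7
Reactants: 11 (2S)-but-3-yne-1,2-diol
Product: 12 (2S)-1-(TBDPS-oxy)but-3-yn-2-ol
Conditions: TBDPSCl (1.0 equiv), imidazole, CH2Cl2, −20 to 0 °C
Reagents that add atoms: tert-butyl(chloro)diphenylsilane (CC(C)(C)[Si](Cl)(c1ccccc1)c1ccccc1)
Why: The bulky silyl chloride should react selectively at the primary hydroxyl group and leave the propargylic secondary hydroxyl free.

Step 8
Reactants: 13 di-tert-butyl malonate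
Product: 14 di-tert-butyl 2-methylidenemalonate
Conditions: paraformaldehyde, KOAc (cat.), Cu(OAc)2 (cat.), AcOH, 95 °C
Reagents that add atoms: paraformaldehyde as formaldehyde (C=O)
Why: Knoevenagel condensation with formaldehyde; the bulky tert-butyl esters keep the methylidenemalonate from polymerising.

Step 9
Reactants: 8 (2E,6Z)-1-bromo-7-iodo-2-methyl-6-(TBDPS-oxymethyl)hepta-2,6-diene; 12 (2S)-1-(TBDPS-oxy)but-3-yn-2-ol
Product: 15 (2S,6E,10Z)-11-iodo-6-methyl-1-(TBDPS-oxy)-10-(TBDPS-oxymethyl)undeca-6,10-dien-3-yn-2-ol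
Conditions: CuI (20 mol%), K2CO3, Bu4NI (cat.), DMF, rt
Reagents that add atoms: none
Why: Copper-catalysed coupling of the terminal alkyne (as its copper acetylide) with the primary allylic bromide (SN2) forms the C8–C9 bond and the skipped enyne, and the free hydroxyl group and the iodoalkene should be tolerated.

Step 10
Reactants: 15 (2S,6E,10Z)-11-iodo-6-methyl-1-(TBDPS-oxy)-10-(TBDPS-oxymethyl)undeca-6,10-dien-3-yn-2-ol
Product: 17 (2S,3Z,6E,10Z)-11-iodo-6-methyl-1-(TBDPS-oxy)-10-(TBDPS-oxymethyl)undeca-3,6,10-trien-2-ol, via alkenylborane 16 (not isolated)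
Conditions: Cy2BH (2.2 equiv), THF, 0 °C; then AcOH, rt; ethanolamine work-up
Reagents that add atoms: none
Why: syn-Hydroboration of the alkyne with the hindered dialkylborane and protonolysis of the alkenyl–boron bond with retention should give the (Z)-alkene, while the trisubstituted alkenes and the iodoalkene are not hydroborated.

Step 11
Reactants: 17 (2S,3Z,6E,10Z)-11-iodo-6-methyl-1-(TBDPS-oxy)-10-(TBDPS-oxymethyl)undeca-3,6,10-trien-2-ol; 14 di-tert-butyl 2-methylidenemalonate
Product: 18 di-tert-butyl 2-({[(2S,3Z,6E,10Z)-11-iodo-6-methyl-1-(TBDPS-oxy)-10-(TBDPS-oxymethyl)undeca-3,6,10-trien-2-yl]oxy}methyl)malonate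
Conditions: NaH (10 mol%), THF, 0 °C
Reagents that add atoms: none
Why: Base-catalysed oxa-Michael addition of the secondary alkoxide to the highly electrophilic methylidenemalonate installs the O6–C13–C11 tether.

Step 12
Reactants: 18 di-tert-butyl 2-({[(2S,3Z,6E,10Z)-11-iodo-6-methyl-1-(TBDPS-oxy)-10-(TBDPS-oxymethyl)undeca-3,6,10-trien-2-yl]oxy}methyl)malonate
Product: 19 2-({[(2S,3Z,6E,10Z)-11-iodo-6-methyl-1-(TBDPS-oxy)-10-(TBDPS-oxymethyl)undeca-3,6,10-trien-2-yl]oxy}methyl)malonic acid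
Conditions: ZnBr2 (5 equiv), CH2Cl2, rt; aqueous work-up at pH 3
Reagents that add atoms: none
Why: ZnBr2-mediated cleavage of tert-butyl esters (loss of 2-methylpropene) gives the malonic acid without protic acid, so the silyl ethers, the allylic ether and the alkenes should survive.

Step 13
Reactants: 19 2-({[(2S,3Z,6E,10Z)-11-iodo-6-methyl-1-(TBDPS-oxy)-10-(TBDPS-oxymethyl)undeca-3,6,10-trien-2-yl]oxy}methyl)malonic acid
Product: 21 (3S,3aR,4S,6aR)-3-[(2E,6Z)-7-iodo-2-methyl-6-(TBDPS-oxymethyl)hepta-2,6-dien-1-yl]-4-(TBDPS-oxymethyl)tetrahydro-1H,3H-furo[3,4-c]furan-1-one, via carboxy lactone 20 (not isolated)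
Conditions: Mn(OAc)3·2H2O (2.2 equiv), KOAc, AcOH, 30 °C, 0.01 M, argon; work-up; then pyridine, toluene, 100 °C
Reagents that add atoms: none
Why: Mn(OAc)3 oxidises the enolised malonic acid to the C11 malonyl radical, which closes the tetrahydrofuran ring A by 5-exo-trig attack on C7 (C11–C7 bond); the C8 radical is then oxidised by a second Mn(OAc)3 within the manganese carboxylate of the cis CO2H, so the γ-lactone ring B closes by 5-exo C–O bond formation (O–C8 bond), and heating expels CO2 from 20. The closest known reaction type is the Mn(OAc)3-mediated oxidative radical cyclisation–lactonisation (double annulation) of unsaturated malonic acids. C7 is set by the C6 carbinol centre: allylic 1,3-strain in the (Z)-alkene holds H-6 in the alkene plane, so the O6-tethered radical adds to the face of C7 anti to the CH2O-TBDPS group and C5′ and C8 end up trans on ring A. C8 is set in the lactone closure, which should place the C9 chain on the convex face of the cis-fused bicyclo[3.3.0] system and so give the 7,8-trans lactone; C11 is fixed as the cis ring fusion and is erased in step 14. The step needs chemoselectivity for C7=C8 over the two trisubstituted alkenes and the iodoalkene and the regiochemistry C11→C7/O→C8, both secured by the C13–O6–C6 tether, which allows only the 5-exo mode at C7. High dilution suppresses intermolecular addition, and leaving out Cu(OAc)2 disfavours loss of an allylic C9 hydrogen from the C8 radical.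

Step 14
Reactants: 21 (3S,3aR,4S,6aR)-3-[(2E,6Z)-7-iodo-2-methyl-6-(TBDPS-oxymethyl)hepta-2,6-dien-1-yl]-4-(TBDPS-oxymethyl)tetrahydro-1H,3H-furo[3,4-c]furan-1-one
Product: 23 (4S,5S)-4-[(1S)-1-hydroxy-2-(TBDPS-oxy)ethyl]-5-[(2E,6Z)-7-iodo-2-methyl-6-(TBDPS-oxymethyl)hepta-2,6-dien-1-yl]-3-methylideneoxolan-2-one, via bromomethyl lactone borinate 22 (not isolated)
Conditions: Me2BBr (1.5 equiv), Et3N (0.2 equiv), CH2Cl2, −78 to −40 °C; then DBU (3 equiv), −40 to 0 °C; aqueous NaHCO3
Reagents that add atoms: none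
Why: Me2BBr should cleave the tetrahydrofuran by SN2 attack of bromide at the unhindered primary C13–O bond, and DBU then eliminates HBr from the α-(bromomethyl) lactone (E1cB) while O6 is still masked as its borinate, which releases the exocyclic methylene and, on work-up, the C6 hydroxyl group.

Step 15
Reactants: 23 (4S,5S)-4-[(1S)-1-hydroxy-2-(TBDPS-oxy)ethyl]-5-[(2E,6Z)-7-iodo-2-methyl-6-(TBDPS-oxymethyl)hepta-2,6-dien-1-yl]-3-methylideneoxolan-2-one
Product: 24 (4S,5S)-4-[(1S)-1,2-dihydroxyethyl]-5-[(2E,6Z)-6-(hydroxymethyl)-7-iodo-2-methylhepta-2,6-dien-1-yl]-3-methylideneoxolan-2-one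
Conditions: HF·pyridine, pyridine/THF, 0 °C to rt
Reagents that add atoms: none
Why: Fluoride cleaves both silyl ethers, and the buffered medium should neither add to the α-methylene lactone nor move the lactone onto the free hydroxyl groups.

Step 16
Reactants: 24 (4S,5S)-4-[(1S)-1,2-dihydroxyethyl]-5-[(2E,6Z)-6-(hydroxymethyl)-7-iodo-2-methylhepta-2,6-dien-1-yl]-3-methylideneoxolan-2-one
Product: 25 (2S,3R)-2-[(2E,6Z)-6-(hydroxymethyl)-7-iodo-2-methylhepta-2,6-dien-1-yl]-4-methylidene-5-oxooxolane-3-carbaldehyde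
Conditions: NaIO4, THF/pH 7 buffer, 0 °C; used crude
Reagents that add atoms: none
Why: Periodate glycol cleavage excises the auxiliary carbon C5′ as formaldehyde and leaves C6 as the aldehyde, while the isolated C15 hydroxyl group is not touched.

Step 17
Reactants: 25 (2S,3R)-2-[(2E,6Z)-6-(hydroxymethyl)-7-iodo-2-methylhepta-2,6-dien-1-yl]-4-methylidene-5-oxooxolane-3-carbaldehyde
Product: 27 (6R,7S,8S)-6,15-dihydroxygermacra-1(10),4,11(13)-trien-12,8-olide (C2 trans to C9; C3 trans to C6), via alkenylchromium species 26 (not isolated)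
Conditions: CrCl2 (10 equiv), NiCl2 (1 mol%), degassed DMSO, rt, slow addition to 0.003 M
Reagents that add atoms: none
Why: Nozaki–Hiyama–Kishi reaction (oxidative addition of zerovalent nickel to the iodoalkene, transmetalation to chromium, addition of the alkenylchromium species to the aldehyde) closes the ten-membered ring at C5–C6 with retention of alkene geometry, and C6 should follow the Felkin–Anh model (attack anti to C8, carbonyl oxygen gauche to C11 and pointing out of the forming ring), which corresponds to 6R.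

Step 18
Reactants: 28 tert-butyl acrylate; 29 acetaldehyde
Product: 30 tert-butyl 3-hydroxy-2-methylidenebutanoate (racemic)
Conditions: DABCO (20 mol%), dioxane/H2O, rt
Reagents that add atoms: none
Why: Morita–Baylis–Hillman reaction.

Step 19
Reactants: 30 tert-butyl 3-hydroxy-2-methylidenebutanoate (racemic)
Product: 31 tert-butyl 3-acetoxy-2-methylidenebutanoate (racemic)
Conditions: Ac2O, pyridine, DMAP (cat.), CH2Cl2, 0 °C
Reagents that add atoms: acetic anhydride (CC(=O)OC(C)=O)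
Why: Acetylation of the secondary allylic alcohol.

Step 20
Reactants: 31 tert-butyl 3-acetoxy-2-methylidenebutanoate (racemic)
Product: 32 tert-butyl (2E)-2-(acetoxymethyl)but-2-enoate
Conditions: DABCO (20 mol%), THF, reflux
Reagents that add atoms: none
Why: DABCO-catalysed 1,3-transposition of the acetate (SN2′ addition of the amine, SN2′ return of acetate) should give the thermodynamically preferred trisubstituted (E)-enoate with the methyl group cis to CH2OAc.

Step 21
Reactants: 32 tert-butyl (2E)-2-(acetoxymethyl)but-2-enoate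
Product: 33 (2E)-2-(acetoxymethyl)but-2-enoic acid
Conditions: CF3CO2H, CH2Cl2, 0 °C to rt
Reagents that add atoms: none
Why: Acidolysis of the tert-butyl ester (loss of 2-methylpropene) leaves the acetate and the enoate intact.

Step 22
Reactants: 27 (6R,7S,8S)-6,15-dihydroxygermacra-1(10),4,11(13)-trien-12,8-olide; 33 (2E)-2-(acetoxymethyl)but-2-enoic acid
Product: 35 (6R,7S,8S)-15-[(2E)-2-(acetoxymethyl)but-2-enoyloxy]-6-hydroxygermacra-1(10),4,11(13)-trien-12,8-olide (target), via mixed anhydride 34 (not isolated)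
Conditions: 33 (1.1 equiv), 2,4,6-trichlorobenzoyl chloride, Et3N, THF, 0 °C; then 27, DMAP, toluene, 0 °C
Reagents that add atoms: none
Why: Yamaguchi esterification, in which the mixed anhydride should acylate the unhindered primary allylic 15-OH much faster than the hindered secondary 6-OH.

**Compound list**

1 | 5-bromo-2-methylpent-2-ene | CC(C)=CCCBr | starting material
2 | prop-2-yn-1-ol | C#CCO | starting material
3 | (4-methylpent-3-en-1-yl)magnesium bromide | CC(C)=CCC[Mg]Br | intermediate (not isolated)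
4 | bromomagnesium alkoxide of (2Z)-3-(bromomagnesio)-2-(4-methylpent-3-en-1-yl)prop-2-en-1-ol | CC(C)=CCC/C(CO[Mg]Br)=C/[Mg]Br | intermediate (not isolated)
5 | (2Z)-3-iodo-2-(4-methylpent-3-en-1-yl)prop-2-en-1-ol | CC(C)=CCC/C(CO)=C/I | intermediate
6 | TBDPS ether of 5 | CC(C)=CCC/C(CO[Si](c1ccccc1)(c1ccccc1)C(C)(C)C)=C/I | intermediate
7 | (2E,6Z)-7-iodo-2-methyl-6-(TBDPS-oxymethyl)hepta-2,6-dien-1-ol | OC/C(C)=C/CC/C(CO[Si](c1ccccc1)(c1ccccc1)C(C)(C)C)=C/I | intermediate
8 | (2E,6Z)-1-bromo-7-iodo-2-methyl-6-(TBDPS-oxymethyl)hepta-2,6-diene | BrC/C(C)=C/CC/C(CO[Si](c1ccccc1)(c1ccccc1)C(C)(C)C)=C/I | intermediate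
9 | (4R)-2,2-dimethyl-1,3-dioxolane-4-carbaldehyde | O=C[C@H]1COC(C)(C)O1 | starting material
10 | (4S)-4-ethynyl-2,2-dimethyl-1,3-dioxolane | C#C[C@H]1COC(C)(C)O1 | intermediate
11 | (2S)-but-3-yne-1,2-diol | C#C[C@H](O)CO | intermediate
12 | (2S)-1-(TBDPS-oxy)but-3-yn-2-ol | C#C[C@H](O)CO[Si](c1ccccc1)(c1ccccc1)C(C)(C)C | intermediate
13 | di-tert-butyl malonate | CC(C)(C)OC(=O)CC(=O)OC(C)(C)C | starting material
14 | di-tert-butyl 2-methylidenemalonate | C=C(C(=O)OC(C)(C)C)C(=O)OC(C)(C)C | intermediate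
15 | (2S,6E,10Z)-11-iodo-6-methyl-1-(TBDPS-oxy)-10-(TBDPS-oxymethyl)undeca-6,10-dien-3-yn-2-ol | CC(C)(C)[Si](c1ccccc1)(c1ccccc1)OC[C@@H](O)C#CC/C(C)=C/CC/C(CO[Si](c1ccccc1)(c1ccccc1)C(C)(C)C)=C/I | intermediate
16 | O6-dicyclohexylborinate of the (3Z)-C8-dicyclohexylboryl alkene from 15 | CC(C)(C)[Si](c1ccccc1)(c1ccccc1)OC[C@@H](OB(C1CCCCC1)C1CCCCC1)/C=C(/B(C1CCCCC1)C1CCCCC1)C/C(C)=C/CC/C(CO[Si](c1ccccc1)(c1ccccc1)C(C)(C)C)=C/I | intermediate (not isolated)
17 | (2S,3Z,6E,10Z)-11-iodo-6-methyl-1-(TBDPS-oxy)-10-(TBDPS-oxymethyl)undeca-3,6,10-trien-2-ol | CC(C)(C)[Si](c1ccccc1)(c1ccccc1)OC[C@@H](O)/C=C\C/C(C)=C/CC/C(CO[Si](c1ccccc1)(c1ccccc1)C(C)(C)C)=C/I | intermediate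
18 | di-tert-butyl 2-({[(2S,3Z,6E,10Z)-11-iodo-6-methyl-1-(TBDPS-oxy)-10-(TBDPS-oxymethyl)undeca-3,6,10-trien-2-yl]oxy}methyl)malonate | CC(C)(C)[Si](c1ccccc1)(c1ccccc1)OC[C@@H](OCC(C(=O)OC(C)(C)C)C(=O)OC(C)(C)C)/C=C\C/C(C)=C/CC/C(CO[Si](c1ccccc1)(c1ccccc1)C(C)(C)C)=C/I | intermediate
19 | 2-({[(2S,3Z,6E,10Z)-11-iodo-6-methyl-1-(TBDPS-oxy)-10-(TBDPS-oxymethyl)undeca-3,6,10-trien-2-yl]oxy}methyl)malonic acid | CC(C)(C)[Si](c1ccccc1)(c1ccccc1)OC[C@@H](OCC(C(=O)O)C(=O)O)/C=C\C/C(C)=C/CC/C(CO[Si](c1ccccc1)(c1ccccc1)C(C)(C)C)=C/I | intermediate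
20 | (3S,3aR,4S,6aR)-3-[(2E,6Z)-7-iodo-2-methyl-6-(TBDPS-oxymethyl)hepta-2,6-dien-1-yl]-1-oxo-4-(TBDPS-oxymethyl)tetrahydro-1H,3H-furo[3,4-c]furan-6a-carboxylic acid | O=C1O[C@@H](C/C(C)=C/CC/C(CO[Si](c3ccccc3)(c3ccccc3)C(C)(C)C)=C/I)[C@@H]2[C@@H](CO[Si](c3ccccc3)(c3ccccc3)C(C)(C)C)OC[C@]12C(=O)O | intermediate (not isolated)
21 | (3S,3aR,4S,6aR)-3-[(2E,6Z)-7-iodo-2-methyl-6-(TBDPS-oxymethyl)hepta-2,6-dien-1-yl]-4-(TBDPS-oxymethyl)tetrahydro-1H,3H-furo[3,4-c]furan-1-one (cis-fused; H-7/H-8 trans) | O=C1O[C@@H](C/C(C)=C/CC/C(CO[Si](c3ccccc3)(c3ccccc3)C(C)(C)C)=C/I)[C@@H]2[C@@H](CO[Si](c3ccccc3)(c3ccccc3)C(C)(C)C)OC[C@H]12 | intermediate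
22 | O6-dimethylborinate of the α-(bromomethyl) lactone from ring A opening of 21 | BrC[C@@H]1C(=O)O[C@@H](C/C(C)=C/CC/C(CO[Si](c2ccccc2)(c2ccccc2)C(C)(C)C)=C/I)[C@@H]1[C@H](OB(C)C)CO[Si](c2ccccc2)(c2ccccc2)C(C)(C)C | intermediate (not isolated)
23 | (4S,5S)-4-[(1S)-1-hydroxy-2-(TBDPS-oxy)ethyl]-5-[(2E,6Z)-7-iodo-2-methyl-6-(TBDPS-oxymethyl)hepta-2,6-dien-1-yl]-3-methylideneoxolan-2-one | C=C1C(=O)O[C@@H](C/C(C)=C/CC/C(CO[Si](c2ccccc2)(c2ccccc2)C(C)(C)C)=C/I)[C@@H]1[C@H](O)CO[Si](c2ccccc2)(c2ccccc2)C(C)(C)C | intermediate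
24 | (4S,5S)-4-[(1S)-1,2-dihydroxyethyl]-5-[(2E,6Z)-6-(hydroxymethyl)-7-iodo-2-methylhepta-2,6-dien-1-yl]-3-methylideneoxolan-2-one | C=C1C(=O)O[C@@H](C/C(C)=C/CC/C(CO)=C/I)[C@@H]1[C@H](O)CO | intermediate
25 | (2S,3R)-2-[(2E,6Z)-6-(hydroxymethyl)-7-iodo-2-methylhepta-2,6-dien-1-yl]-4-methylidene-5-oxooxolane-3-carbaldehyde | C=C1C(=O)O[C@@H](C/C(C)=C/CC/C(CO)=C/I)[C@@H]1C=O | intermediate
26 | C5-dichlorochromium alkenyl species from 25 | C=C1C(=O)O[C@@H](C/C(C)=C/CC/C(CO)=C/[Cr](Cl)Cl)[C@@H]1C=O | intermediate (not isolated)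
27 | (6R,7S,8S)-6,15-dihydroxygermacra-1(10),4,11(13)-trien-12,8-olide (C2 trans to C9; C3 trans to C6) | C=C1C(=O)O[C@H]2C/C(C)=C/CC/C(CO)=C/[C@@H](O)[C@H]12 | intermediate
28 | tert-butyl acrylate | C=CC(=O)OC(C)(C)C | starting material
29 | acetaldehyde | CC=O | starting material
30 | tert-butyl 3-hydroxy-2-methylidenebutanoate (racemic) | CC(O)C(=C)C(=O)OC(C)(C)C | intermediate
31 | tert-butyl 3-acetoxy-2-methylidenebutanoate (racemic) | CC(OC(C)=O)C(=C)C(=O)OC(C)(C)C | intermediate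
32 | tert-butyl (2E)-2-(acetoxymethyl)but-2-enoate | CC(C)(C)OC(=O)/C(=C/C)COC(C)=O | intermediate
33 | (2E)-2-(acetoxymethyl)but-2-enoic acid | OC(=O)/C(=C/C)COC(C)=O | intermediate
34 | mixed anhydride of 33 and 2,4,6-trichlorobenzoic acid | O=C(OC(=O)/C(=C/C)COC(C)=O)c1c(Cl)cc(Cl)cc1Cl | intermediate (not isolated)
35 | (6R,7S,8S)-15-[(2E)-2-(acetoxymethyl)but-2-enoyloxy]-6-hydroxygermacra-1(10),4,11(13)-trien-12,8-olide | C=C1C(=O)O[C@H]2C/C(C)=C/CC/C(COC(=O)/C(=C/C)COC(C)=O)=C/[C@@H](O)[C@H]12 | target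

**Step count**

Total: 22 steps. Longest linear sequence: 14 steps (steps 1–4, 9–17 and 22).

**Steps most likely to fail**

Step 13. The malonyl radical may add to C7 with incomplete facial control. Oxidation of the C8 radical may also be diverted to loss of an allylic hydrogen or to a hydride shift instead of C–O closure. The fallback separates the two bond formations. It sets out from 18: α-iodination (NaH, N-iodosuccinimide, THF, 0 °C) should give the iodomalonate F1. Iodine-atom-transfer 5-exo cyclisation (Et3B, trace air, benzene, rt) should then form the C11–C7 bond and give the tetrahydrofuran iodide F2 as C8 epimers. Silver-assisted closure (AgOSO2CF3, 2,6-lutidine, CH2Cl2, −20 °C) lets the cis tert-butyl ester oxygen displace iodide at C8 with loss of 2-methylpropene, giving the lactone tert-butyl ester F3. ZnBr2 in CH2Cl2 cleaves the remaining tert-butyl ester and returns the route at 20, which is decarboxylated to 21 as in step 13.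

Step 14. Bromide may attack the secondary C6–O bond or a silyl ether instead of the primary C13–O bond, and the freed 6-OH may migrate onto the lactone carbonyl. The fallback opens ring A from the lactone side. It sets out from 21: KN(SiMe3)2 in THF at −78 °C should give the potassium lactone enolate F4. On warming to −40 °C this should expel O6 from C13 (E1cB) to give the potassium alkoxide F5. Quenching with AcOH at −78 °C, before the alkoxide can attack the lactone, returns the route at 23.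

Step 17. Oligomerisation may compete at the dilution that is practical, and the addition may show poor facial selectivity at C6. The fallback corrects C6 by inversion. It sets out from 25: if the ring closure gives mainly the 6S diol F6, this is acylated at O15 exactly as in step 22 to give the 6-epi ester F7. Mitsunobu reaction with formic acid (PPh3, diisopropyl azodicarboxylate, THF, 0 °C) should invert C6 and give the 6R formate F8. Mild methanolysis of the formate (KHCO3, MeOH, 0 °C), which should spare the acetate and the enoate ester, returns the route at 35.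

Further compounds
F1 | step 13 | di-tert-butyl 2-iodo-2-({[(2S,3Z,6E,10Z)-11-iodo-6-methyl-1-(TBDPS-oxy)-10-(TBDPS-oxymethyl)undeca-3,6,10-trien-2-yl]oxy}methyl)malonate | CC(C)(C)[Si](c1ccccc1)(c1ccccc1)OC[C@@H](OCC(I)(C(=O)OC(C)(C)C)C(=O)OC(C)(C)C)/C=C\C/C(C)=C/CC/C(CO[Si](c1ccccc1)(c1ccccc1)C(C)(C)C)=C/I
F2 | step 13 | di-tert-butyl (4S,5S)-4-[(3E,7Z)-1,8-diiodo-3-methyl-7-(TBDPS-oxymethyl)octa-3,7-dien-2-yl]-5-(TBDPS-oxymethyl)oxolane-3,3-dicarboxylate (C8 epimers; 4,5-trans) | CC(C)(C)OC(=O)C1(C(=O)OC(C)(C)C)CO[C@H](CO[Si](c2ccccc2)(c2ccccc2)C(C)(C)C)[C@H]1C(I)C/C(C)=C/CC/C(CO[Si](c2ccccc2)(c2ccccc2)C(C)(C)C)=C/I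
F3 | step 13 | tert-butyl ester of 20 | O=C1O[C@@H](C/C(C)=C/CC/C(CO[Si](c3ccccc3)(c3ccccc3)C(C)(C)C)=C/I)[C@@H]2[C@@H](CO[Si](c3ccccc3)(c3ccccc3)C(C)(C)C)OC[C@]12C(=O)OC(C)(C)C
F4 | step 14 | potassium enolate of 21 (C11=C12–OK) | [K+].[O-]C1=C2CO[C@H](CO[Si](c3ccccc3)(c3ccccc3)C(C)(C)C)[C@H]2[C@H](C/C(C)=C/CC/C(CO[Si](c3ccccc3)(c3ccccc3)C(C)(C)C)=C/I)O1
F5 | step 14 | potassium C6 alkoxide of 23 | [K+].C=C1C(=O)O[C@@H](C/C(C)=C/CC/C(CO[Si](c2ccccc2)(c2ccccc2)C(C)(C)C)=C/I)[C@@H]1[C@H]([O-])CO[Si](c2ccccc2)(c2ccccc2)C(C)(C)C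
F6 | step 17 | (6S,7S,8S)-6,15-dihydroxygermacra-1(10),4,11(13)-trien-12,8-olide (6-epimer of 27) | C=C1C(=O)O[C@H]2C/C(C)=C/CC/C(CO)=C/[C@H](O)[C@H]12
F7 | step 17 | 6-epimer of 35 | C=C1C(=O)O[C@H]2C/C(C)=C/CC/C(COC(=O)/C(=C/C)COC(C)=O)=C/[C@H](O)[C@H]12
F8 | step 17 | 6-O-formate of 35 (6R) | C=C1C(=O)O[C@H]2C/C(C)=C/CC/C(COC(=O)/C(=C/C)COC(C)=O)=C/[C@@H](OC=O)[C@H]12
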